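Numbering the target as a furo[3,2-b]furan-2-one (O1, C2=O, C3, C3a, O4, C5, C6, C6a), the lactone carbons C2–C3 sit as a two-carbon unit on the vicinal fusion atoms C6a and C3a of the tetrahydrofuran ring, C3a bearing O4. That is the pattern a ketene leaves on an enol ether. Dichloroketene therefore adds across C3a=C6a of an enantiopure 2-(silyloxymethyl)-2,4-dimethyl-2,3-dihydrofuran, forming the C3–C3a and C2–C6a bonds, the cis-fused four-membered ring and both fusion stereocentres at once. Dechlorination and Baeyer–Villiger insertion of O1 at quaternary C6a then give the lactone, and the silyloxymethyl arm is later extended to the 12-phenyldodecyl chain.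

Key step: step 6

Remark: TBDPS = tert-butyldiphenylsilyl; the methyl-bearing carbon made in step 3 (compounds 5–9) and the CHCl carbon of 14 form as epimer mixtures and are left undefined in the SMILES because steps 5 and 7 erase them; steps 11–13 are the side branch that makes the chain reagent.

Step 1
Reactants: 1 (S)-2-methylglycidol; 2 isopropenylmagnesium bromide
Product: 3 (2R)-2,4-dimethylpent-4-ene-1,2-diol
Conditions: CuI (10 mol%), THF, −30 → 0 °C (2.5 equiv of 2)
Reagents that add atoms: none
Why: Copper-catalysed Grignard opening of an epoxide: once the first equivalent has deprotonated the hydroxyl, the organocopper species attacks the unhindered CH2 terminus in an SN2 fashion, so the quaternary stereocentre is carried over untouched (its descriptor changes from S to R only because the CIP priorities change).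

Step 2
Reactants: 3 (2R)-2,4-dimethylpent-4-ene-1,2-diol
Product: 4 (2R)-1-(TBDPS-oxy)-2,4-dimethylpent-4-en-2-ol
Conditions: TBDPSCl, imidazole, CH2Cl2, 0 °C → rt
Reagents that add atoms: tert-butyl(chloro)diphenylsilane, CC(C)(C)[Si](Cl)(c1ccccc1)c1ccccc1
Why: Imidazole-promoted silylation is selective for the primary over the hindered tertiary hydroxyl, and this silyl group is chosen because it tolerates ZnCl2, acetic acid and peracid later and gives the oxymethyl arm the bulk that step 6 relies on.

Step 3
Reactants: 4 (2R)-1-(TBDPS-oxy)-2,4-dimethylpent-4-en-2-ol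
Product: 6 (4R)-5-(TBDPS-oxy)-2,4-dimethylpentane-1,4-diol, via alkylborane 5 (not isolated)
Conditions: 9-BBN, THF, 0 °C → rt; then NaOH, H2O2, H2O, 0 °C → rt
Reagents that add atoms: hydrogen peroxide, OO
Why: Brown hydroboration–oxidation places boron on the terminal carbon of the 1,1-disubstituted alkene (anti-Markovnikov) and alkaline peroxide replaces it by hydroxyl with retention; the new methyl-bearing stereocentre forms unselectively, which is harmless because it becomes sp2 in step 5.

Step 4
Reactants: 6 (4R)-5-(TBDPS-oxy)-2,4-dimethylpentane-1,4-diol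
Product: 8 (5R)-5-(TBDPS-oxymethyl)-3,5-dimethyloxolan-2-ol (lactol), via hydroxy aldehyde 7 (not isolated)
Conditions: (COCl)2, DMSO, CH2Cl2, −78 °C; then Et3N, −78 °C → rt
Reagents that add atoms: none
Why: Swern oxidation can only convert the primary alcohol (the tertiary one has no carbinol hydrogen) and the γ-hydroxy aldehyde closes spontaneously to the five-membered lactol; the activated sulfoxide is spent at low temperature before the lactol appears, which should keep over-oxidation to the lactone small.

Step 5
Reactants: 8 (5R)-5-(TBDPS-oxymethyl)-3,5-dimethyloxolan-2-ol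
Product: 10 (R)-tert-butyl[(2,4-dimethyl-2,3-dihydrofuran-2-yl)methoxy]diphenylsilane, via lactol mesylate 9 (not isolated)
Conditions: MsCl, Et3N, CH2Cl2, −40 °C → reflux
Reagents that add atoms: none
Why: Glycal-type dehydration of a lactol: the anomeric mesylate ionises with help from the ring oxygen and Et3N removes the only β-hydrogen, giving the trisubstituted cyclic enol ether without touching the quaternary stereocentre.

Step 6
Reactants: 10 (R)-tert-butyl[(2,4-dimethyl-2,3-dihydrofuran-2-yl)methoxy]diphenylsilane; 11 trichloroacetyl chloride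
Product: 13 (1R,3R,5S)-3-(TBDPS-oxymethyl)-7,7-dichloro-3,5-dimethyl-2-oxabicyclo[3.2.0]heptan-6-one, via dichloroketene 12 (not isolated)
Conditions: Zn–Cu couple, DME, Et2O, 0 °C → rt (11 added slowly)
Reagents that add atoms: none
Why: Zinc reduces 11 to dichloroketene 12, whose electrophilic carbonyl carbon is attacked by the nucleophilic, methyl-bearing C4 of the enol ether while the oxygen-bearing C5 bonds to the CCl2 carbon, in a concerted but asynchronous thermal [2+2] cycloaddition with orthogonal approach of the ketene. This is the classical dichloroketene–enol ether cycloaddition, well established for dihydrofurans, dihydropyrans and glycals. The four-membered ring is closed by this intermolecular cycloaddition across the endocyclic C4=C5 bond, suprafacial on the alkene, so it can only be cis-fused to the oxolane. The two new stereocentres, bridgeheads C1 and C5 of 13, are set together, and their sense is controlled by the existing quaternary carbon: the ketene should approach the face anti to the bulky CH2O-TBDPS arm and syn to the small methyl group. Regioselectivity comes from polarisation of the enol ether by the ring oxygen, and facial selectivity from the size difference of the two groups on C2, which is why the large silyl ether is used. DME ties up ZnCl2 so that the acid-labile enol ether should survive.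

Step 7
Reactants: 13 (1R,3R,5S)-3-(TBDPS-oxymethyl)-7,7-dichloro-3,5-dimethyl-2-oxabicyclo[3.2.0]heptan-6-one
Product: 15 (1S,3R,5S)-3-(TBDPS-oxymethyl)-3,5-dimethyl-2-oxabicyclo[3.2.0]heptan-6-one, via monochloro ketone 14 (not isolated)
Conditions: Zn dust, AcOH, rt → 50 °C
Reagents that add atoms: none
Why: Reductive dechlorination of an α,α-dichloro ketone by zinc in acetic acid runs through zinc enolates that are protonated faster than they could expel the β ring oxygen, and neither the stereocentres nor the silyl ether are affected.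

Step 8
Reactants: 15 (1S,3R,5S)-3-(TBDPS-oxymethyl)-3,5-dimethyl-2-oxabicyclo[3.2.0]heptan-6-one
Product: 16 (3aS,5R,6aS)-5-(TBDPS-oxymethyl)-5,6a-dimethyltetrahydrofuro[3,2-b]furan-2(3H)-one
Conditions: mCPBA, CH2Cl2, 0 °C → rt
Reagents that add atoms: 3-chloroperoxybenzoic acid, OOC(=O)c1cccc(Cl)c1
Why: Baeyer–Villiger oxidation driven by release of cyclobutanone strain: in the Criegee intermediate the quaternary bridgehead carbon migrates in preference to the CH2 group and with retention, so oxygen is inserted at the methyl-bearing fusion carbon and the cis fusion is kept.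

Step 9
Reactants: 16 (3aS,5R,6aS)-5-(TBDPS-oxymethyl)-5,6a-dimethyltetrahydrofuro[3,2-b]furan-2(3H)-one
Product: 17 (3aS,5R,6aS)-5-(hydroxymethyl)-5,6a-dimethyltetrahydrofuro[3,2-b]furan-2(3H)-one
Conditions: Bu4NF, AcOH, THF, rt
Reagents that add atoms: none
Why: Fluoride-mediated silyl ether cleavage, buffered with acetic acid so that the medium stays non-basic and the β-alkoxy lactone is neither enolised nor opened.

Step 10
Reactants: 17 (3aS,5R,6aS)-5-(hydroxymethyl)-5,6a-dimethyltetrahydrofuro[3,2-b]furan-2(3H)-one
Product: 18 (3aS,5R,6aS)-5,6a-dimethyl-2-oxohexahydrofuro[3,2-b]furan-5-carbaldehyde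
Conditions: Dess–Martin periodinane, CH2Cl2, rt
Reagents that add atoms: none
Why: Dess–Martin oxidation of the primary alcohol under near-neutral conditions gives an aldehyde that has no α-hydrogen and therefore cannot epimerise.

Step 11
Reactants: 19 11-phenylundecanoic acid
Product: 20 11-phenylundecan-1-ol
Conditions: LiAlH4, THF, 0 °C → reflux
Reagents that add atoms: none
Why: Hydride reduction of a carboxylic acid to the primary alcohol, with the isolated phenyl ring inert.

Step 12
Reactants: 20 11-phenylundecan-1-ol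
Product: 21 (11-iodoundecyl)benzene
Conditions: PPh3, I2, imidazole, CH2Cl2, 0 °C → rt
Reagents that add atoms: iodine, II
Why: Appel-type iodination: iodide displaces the alkoxyphosphonium leaving group at the unhindered primary carbon.

Step 13
Reactants: 21 (11-iodoundecyl)benzene
Product: 22 triphenyl(11-phenylundecyl)phosphonium iodide
Conditions: PPh3, MeCN, reflux
Reagents that add atoms: triphenylphosphine, c1ccc(cc1)P(c1ccccc1)c1ccccc1
Why: Quaternisation of triphenylphosphine by SN2 displacement of a primary iodide.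

Step 14
Reactants: 18 (3aS,5R,6aS)-5,6a-dimethyl-2-oxohexahydrofuro[3,2-b]furan-5-carbaldehyde; 22 triphenyl(11-phenylundecyl)phosphonium iodide
Product: 24 (3aS,5R,6aS)-5,6a-dimethyl-5-[(1Z)-12-phenyldodec-1-en-1-yl]tetrahydrofuro[3,2-b]furan-2(3H)-one, via ylide 23 (not isolated)
Conditions: NaN(SiMe3)2 (slightly less than 22), THF, 0 °C; then 18, −78 °C → rt
Reagents that add atoms: none
Why: Wittig olefination: the non-stabilised ylide should add to the aldehyde at −78 °C much faster than it attacks or deprotonates the γ-lactone, giving mainly the Z alkene through the kinetic cis-oxaphosphetane; the geometry is irrelevant because the alkene is hydrogenated next, and no stereocentre is touched.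

Step 15
Reactants: 24 (3aS,5R,6aS)-5,6a-dimethyl-5-[(1Z)-12-phenyldodec-1-en-1-yl]tetrahydrofuro[3,2-b]furan-2(3H)-one
Product: 25 plakortone L, (3aS,5S,6aS)-5,6a-dimethyl-5-(12-phenyldodecyl)tetrahydrofuro[3,2-b]furan-2(3H)-one
Conditions: H2 (1 atm), 10% Pd/C, EtOAc, rt
Reagents that add atoms: none
Why: Heterogeneous catalytic hydrogenation saturates the disubstituted alkene while the benzene ring and lactone are inert at 1 atm, and the neutral solvent should keep hydrogenolysis of the allylic C–O bond minimal.

Compound list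
1 | (S)-2-methylglycidol, [(2S)-2-methyloxiran-2-yl]methanol | C[C@]1(CO)CO1 | starting material
2 | isopropenylmagnesium bromide | CC(=C)[Mg]Br | starting material
3 | (2R)-2,4-dimethylpent-4-ene-1,2-diol | C[C@](O)(CO)CC(C)=C | intermediate
4 | (2R)-1-(TBDPS-oxy)-2,4-dimethylpent-4-en-2-ol | C[C@](O)(CO[Si](c1ccccc1)(c1ccccc1)C(C)(C)C)CC(C)=C | intermediate
5 | alkylborane, (2R)-5-(9-borabicyclo[3.3.1]nonan-9-yl)-1-(TBDPS-oxy)-2,4-dimethylpentan-2-ol (C4 epimers, formed in the flask) | C[C@](O)(CO[Si](c1ccccc1)(c1ccccc1)C(C)(C)C)CC(C)CB1C2CCCC1CCC2 | intermediate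
6 | (4R)-5-(TBDPS-oxy)-2,4-dimethylpentane-1,4-diol (C2 epimers) | C[C@](O)(CO[Si](c1ccccc1)(c1ccccc1)C(C)(C)C)CC(C)CO | intermediate
7 | hydroxy aldehyde, (4R)-5-(TBDPS-oxy)-4-hydroxy-2,4-dimethylpentanal (formed in the flask) | C[C@](O)(CO[Si](c1ccccc1)(c1ccccc1)C(C)(C)C)CC(C)C=O | intermediate
8 | lactol, (5R)-5-(TBDPS-oxymethyl)-3,5-dimethyloxolan-2-ol (C2/C3 mixture) | C[C@]1(CO[Si](c2ccccc2)(c2ccccc2)C(C)(C)C)CC(C)C(O)O1 | intermediate
9 | lactol mesylate, (5R)-5-(TBDPS-oxymethyl)-3,5-dimethyloxolan-2-yl methanesulfonate (formed in the flask) | C[C@]1(CO[Si](c2ccccc2)(c2ccccc2)C(C)(C)C)CC(C)C(OS(C)(=O)=O)O1 | intermediate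
10 | (R)-tert-butyl[(2,4-dimethyl-2,3-dihydrofuran-2-yl)methoxy]diphenylsilane | C[C@]1(CO[Si](c2ccccc2)(c2ccccc2)C(C)(C)C)CC(C)=CO1 | intermediate
11 | trichloroacetyl chloride | ClC(Cl)(Cl)C(Cl)=O | starting material
12 | dichloroketene (formed in the flask) | ClC(Cl)=C=O | intermediate
13 | (1R,3R,5S)-3-(TBDPS-oxymethyl)-7,7-dichloro-3,5-dimethyl-2-oxabicyclo[3.2.0]heptan-6-one | C[C@]1(CO[Si](c3ccccc3)(c3ccccc3)C(C)(C)C)C[C@]2(C)C(=O)C(Cl)(Cl)[C@@H]2O1 | intermediate
14 | monochloro ketone, (1R,3R,5S)-3-(TBDPS-oxymethyl)-7-chloro-3,5-dimethyl-2-oxabicyclo[3.2.0]heptan-6-one (C7 epimers, formed in the flask) | C[C@]1(CO[Si](c3ccccc3)(c3ccccc3)C(C)(C)C)C[C@]2(C)C(=O)C(Cl)[C@@H]2O1 | intermediate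
15 | (1S,3R,5S)-3-(TBDPS-oxymethyl)-3,5-dimethyl-2-oxabicyclo[3.2.0]heptan-6-one | C[C@]1(CO[Si](c3ccccc3)(c3ccccc3)C(C)(C)C)C[C@]2(C)C(=O)C[C@@H]2O1 | intermediate
16 | (3aS,5R,6aS)-5-(TBDPS-oxymethyl)-5,6a-dimethyltetrahydrofuro[3,2-b]furan-2(3H)-one | C[C@]1(CO[Si](c3ccccc3)(c3ccccc3)C(C)(C)C)C[C@]2(C)OC(=O)C[C@@H]2O1 | intermediate
17 | (3aS,5R,6aS)-5-(hydroxymethyl)-5,6a-dimethyltetrahydrofuro[3,2-b]furan-2(3H)-one | C[C@]1(CO)C[C@]2(C)OC(=O)C[C@@H]2O1 | intermediate
18 | (3aS,5R,6aS)-5,6a-dimethyl-2-oxohexahydrofuro[3,2-b]furan-5-carbaldehyde | C[C@]1(C=O)C[C@]2(C)OC(=O)C[C@@H]2O1 | intermediate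
19 | 11-phenylundecanoic acid | OC(=O)CCCCCCCCCCc1ccccc1 | starting material
20 | 11-phenylundecan-1-ol | OCCCCCCCCCCCc1ccccc1 | intermediate
21 | (11-iodoundecyl)benzene | ICCCCCCCCCCCc1ccccc1 | intermediate
22 | triphenyl(11-phenylundecyl)phosphonium iodide | [I-].c1ccccc1CCCCCCCCCCC[P+](c1ccccc1)(c1ccccc1)c1ccccc1 | intermediate
23 | ylide, triphenyl(11-phenylundecylidene)phosphorane (formed in the flask) | c1ccccc1CCCCCCCCCCC=P(c1ccccc1)(c1ccccc1)c1ccccc1 | intermediate
24 | (3aS,5R,6aS)-5,6a-dimethyl-5-[(1Z)-12-phenyldodec-1-en-1-yl]tetrahydrofuro[3,2-b]furan-2(3H)-one | C[C@]1(/C=C\CCCCCCCCCCc3ccccc3)C[C@]2(C)OC(=O)C[C@@H]2O1 | intermediate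
25 | plakortone L, (3aS,5S,6aS)-5,6a-dimethyl-5-(12-phenyldodecyl)tetrahydrofuro[3,2-b]furan-2(3H)-one | C[C@]1(CCCCCCCCCCCCc2ccccc2)C[C@]2(C)OC(=O)C[C@@H]2O1 | target

Total step count: 15. Longest linear sequence: 12 steps (steps 1–10, 14 and 15); steps 11–13 are a three-step side branch.

Steps most likely to fail

1. Step 6. The dihydrofuran is nearly flat, and the methyl and silyloxymethyl groups may not differ enough near the ring, so the ketene may add to both faces. The enol ether may also be hydrolysed or oligomerised by ZnCl2 before it is trapped. The fallback sets out from alkene 4 and builds the bicycle by a different ring construction. Ozonolysis (O3, CH2Cl2, −78 °C; then PPh3) would give the β-hydroxy ketone (4R)-5-(TBDPS-oxy)-4-hydroxy-4-methylpentan-2-one F1. Addition of vinylmagnesium bromide (THF, −78 °C) would give the tertiary ene-diol as two epimers. The needed one, (2R,4S)-1-(TBDPS-oxy)-2,4-dimethylhex-5-ene-2,4-diol F2, would be separated by chromatography. Oxidative hydroxycyclisation–carbonylation–lactonisation with divalent palladium (PdCl2 cat., CuCl2, NaOAc, AcOH, CO 1 atm, rt) would then close the oxolane by 5-exo oxypalladation and the lactone by CO insertion and capture of the acyl group by the allylic hydroxyl. This can only give the cis-fused bicycle, and the route is rejoined at lactone 16.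

2. Step 14. The basic ylide may deprotonate the lactone α-CH2, after which the ring oxygen is lost by β-elimination. Alternatively, addition to the hindered aldehyde may be slow enough for the ylide to attack the lactone carbonyl. The fallback sets out from aldehyde 18 and iodide 21 and replaces the olefination by a non-basic addition followed by deoxygenation. Cobalt-catalysed alkylchromium addition (CrCl2, cobalt phthalocyanine C32H16CoN8 cat., DMF, rt), a Nozaki–Hiyama-type reaction that leaves lactones alone, would give the secondary alcohol (3aS,5R,6aS)-5-(1-hydroxy-12-phenyldodecyl)-5,6a-dimethyltetrahydrofuro[3,2-b]furan-2(3H)-one F3 as a carbinol epimer mixture. Acylation with PhOC(S)Cl and DMAP (MeCN, rt) would give the thionocarbonate O-[1-((3aS,5R,6aS)-5,6a-dimethyl-2-oxohexahydrofuro[3,2-b]furan-5-yl)-12-phenyldodecyl] O-phenyl carbonothioate F4. Barton–McCombie deoxygenation (Bu3SnH, AIBN, toluene, 90 °C) would then remove the oxygen and give plakortone L 25 directly, bypassing steps 14 and 15.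

3. Step 5. The anomeric mesylate or chloride may eliminate incompletely, and the acid-sensitive enol ether may be hydrated or dimerised during isolation. The fallback sets out from lactol 8 and avoids anomeric halides. Acetalisation (MeOH, PPTS, rt) would give the methyl acetal tert-butyl{[(2R)-5-methoxy-2,4-dimethyloxolan-2-yl]methoxy}diphenylsilane F5. Treatment with Me3SiOTf and i-Pr2NEt (CH2Cl2, −20 °C → rt) would ionise the acetal to the ring oxocarbenium ion and remove the C4 proton under constantly basic conditions, returning to the route at dihydrofuran 10.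

Further compounds
F1 | step 6 | (4R)-5-(TBDPS-oxy)-4-hydroxy-4-methylpentan-2-one | C[C@](O)(CO[Si](c1ccccc1)(c1ccccc1)C(C)(C)C)CC(C)=O
F2 | step 6 | (2R,4S)-1-(TBDPS-oxy)-2,4-dimethylhex-5-ene-2,4-diol | C[C@](O)(CO[Si](c1ccccc1)(c1ccccc1)C(C)(C)C)C[C@](C=C)(C)O
F3 | step 14 | (3aS,5R,6aS)-5-(1-hydroxy-12-phenyldodecyl)-5,6a-dimethyltetrahydrofuro[3,2-b]furan-2(3H)-one (carbinol epimers) | C[C@]1(C(O)CCCCCCCCCCCc3ccccc3)C[C@]2(C)OC(=O)C[C@@H]2O1
F4 | step 14 | O-[1-((3aS,5R,6aS)-5,6a-dimethyl-2-oxohexahydrofuro[3,2-b]furan-5-yl)-12-phenyldodecyl] O-phenyl carbonothioate | C[C@]1(C(OC(=S)Oc3ccccc3)CCCCCCCCCCCc3ccccc3)C[C@]2(C)OC(=O)C[C@@H]2O1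
F5 | step 5 | tert-butyl{[(2R)-5-methoxy-2,4-dimethyloxolan-2-yl]methoxy}diphenylsilane | C[C@]1(CO[Si](c2ccccc2)(c2ccccc2)C(C)(C)C)CC(C)C(OC)O1
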